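## Structural features

Locants used throughout: C1=C10 is the ring alkene (methyl on C10), C2 the O-bearing CH, C3 the ring CH2, C4 the quaternary carbon, C5 the ring-fusion CH, C6 and C7 the cyclopropane CH carbons, C8 and C9 the ring D methylenes, C11 the CMe2 carbon, C7' the benzylic CH. Ring A is the arene, B the oxepane, C the cyclopentane, D the cycloheptene, E the cyclopropane.

- The target joins a 2,4-diformylphloroglucinol (ring A) to a 5-7-3 sesquiterpenoid twice: through a phenolic oxygen to C2 and through C7' (which also carries the isobutyl group) to quaternary C4. Ring B therefore bridges C2 and C4 of ring C.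
- Ring C is fused at C1–C5 to ring D, which holds the tetrasubstituted C1=C10 alkene and is cis-fused at C6–C7 to the gem-dimethylcyclopropane ring E.
- There are six stereocentres. C7', C4, C5, C6 and C7 form an unbroken chain and C2 sits 1,3 to C4 across ring C. H5 is anti to H6 and syn to C11, the C4 methyl is cis to C6, and the C2 oxygen is cis to C7'.
- Fragile groups: the C2–O bond is allylic to a tetrasubstituted alkene and has an acidic phenol as leaving group; ring E lies one atom from any charge at C5; ring A carries two aldehydes and three acidic hydroxyls.
- The real difficulty is quaternary C4 wedged between C5 and C7', together with the bridged ring B with defined C2 and C7'.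
- The feature used: C7' is bonded to C4 next to C5. C7', C4, C3, C2, C1 and C5 can therefore first be a cyclohexa-1,4-diene formed by cycloaddition across C1–C5 and C2–C3, which closes ring D onto ring E in the same event. A 1,2-shift of C5 from C7' to C4 then contracts that ring to ring C and expels C7' as the aldehyde on C4.

## Logic of the disconnections

20 to 19. No skeletal bond is cut; the isobutyl group is traced back to a methallyl group. An isobutyl nucleophile compatible with a benzylic cation and two aryl aldehydes is not available, an allylsilane is. The forward step must reduce only the 1,1-disubstituted alkene.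

19 to 14, 16 and 17. The bonds cut are C2–O, C7'–aryl and C7'–CH2. All three lie at positions that stabilise positive charge, so one acid-mediated operation can form them. This removes ring B and the whole arene and leaves a tricyclic terpenoid with two latent cations. The forward step must close ring B before the carbon nucleophile meets C7', and must keep 17 away from the allyl cation.

16 to 15. Two aryl–CHO bonds are cut. The symmetric triol needs only twofold electrophilic formylation, which must stop before the third position reacts.

14 to 13 to 12. The C10–CH3 bond is cut, then the acetal is returned to the aldehyde. Methyl addition turns the enone into a tertiary allylic alcohol whose ionisation places the alkene at C1=C10 and the electrophilic site at C2. The aldehyde must be masked first, and the methyl must add 1,2 without enolisation.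

12 to 11 to 10. In the reverse sense C4–C5 is cut and C5–C7' restored, giving an epoxide across C4–C7', then the oxygen is removed. A quaternary carbon bearing CHO next to a ring-fusion CH is the signature of an epoxide-to-aldehyde ring contraction. The quaternary stereocentre becomes a trisubstituted ring alkene. The forward steps need epoxidation of the right alkene on the face anti to C6 and migration of C5 anti to the leaving oxygen.

10 to 9. C1–C5 and C2–C3 are cut in a retro-(4+2) sense. Two rings and the C5 stereocentre disappear and a monocyclic cyclopropane with two cis arms remains. The forward step needs an E diene, face selection at C5 by ring E, and a temperature the cis-dienylcyclopropane tolerates.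

9 to 8 to 6 and 7. The C10–C1 bond (acyl–alkynyl) and the C5=C7' alkene are cut. This separates the dienophile, the diene carbons and the carene-derived core. The olefination must be E-selective and must not epimerise the cis-aldehyde.

6 to 4 to 3 to 1. The amide C–N bond is cut, the carboxyl carbon C10 is traced to a methyl ketone, and the two carbonyls to the ring alkene of 1. Both cyclopropane stereocentres then come from the chiral pool. The forward steps must tell the two carbonyls of the ozonolysis product apart.

## Other disconnections considered

Alternative 1: The cut is C1–C5 and C8–C9 (with a transient C1–C6 bond). The acyclic vinyl diazoketone A1 would be treated with Rh2(OAc)4; the carbenoid at C1 cyclopropanates the near alkene of the E diene and the resulting cis-divinylcyclopropane undergoes a Cope shift to the hydroazulenone A2.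
- In its favour: rings C and D form in one operation, the Cope step is stereospecific, and aryl and isobutyl are already on C7'.
- Better than the chosen plan on one point: C1=C10 and the C2 oxygen (as ketone) appear directly where the target needs them, so neither methyl re-addition nor allylic transposition is required.
- Against it: the contiguous C4/C7' pair must be set in an open chain before the key step; C5 is controlled only by the face preference of a five-atom tether at a quaternary carbon whose two substituents differ modestly; ring E must be added afterwards by dimethylcarbene transfer to C6=C7; the chiral pool is not used; a vinyl diazoketone can close to a pyrazole; the formyl groups must be introduced at the end.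
- Comparison: mechanistically more convergent for rings C and D, but the hardest stereochemical problem is left unsupported and ring E costs extra steps, so no gain in step economy is expected.

Alternative 2: The cut is two C–C bonds of ring A. The C2 ethynyl ether A3 would be heated with 3-(benzyloxy)cyclobutenone A4 to give, by vinylketene formation, (2+2) addition, four-electron opening and six-electron closure, the aryl ether A5.
- In its favour, and better than the chosen plan on this point: the C2–O bond and its configuration exist before the arene does, so O- versus C-alkylation of a phloroglucinol cannot compete. The conditions are neutral, and the regiochemistry of the 1,3,5-trioxygenated ring is inherent.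
- Against it: A3 is an allyl alkynyl ether (C2 is allylic to C1=C10) and is expected to undergo a [3,3] shift to a ketene well below the benzannulation temperature. The disconnection removes no terpenoid ring, so the tricyclic core must still be made as in the chosen plan. After A5, ring B closure at C7', alkylation of C7', debenzylation and twofold formylation all remain.
- Comparison: equal on the terpenoid part, which it does not address; longer overall; and its precursor is mechanistically doubtful.

Alternative 3: The cut is C4–C5 and C1–C2. The bicyclic cycloheptenone A6 and the axially chiral allenylsilane A7 would combine with TiCl4: the allene terminus adds to C5, silicon shifts, and the enolate closes ring C to give A8.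
- Better than the chosen plan on two points: A6 is only two steps from 1 (ozonolysis, aldol condensation), so rings D and E arrive earlier and more cheaply; and C7' is carried as a protected alcohol, so the aldehyde/ketone chemoselectivity problem never arises. Ring C and quaternary C4 form in one step.
- Equal to the chosen plan: C5 is set by attack anti to C11 in both.
- Against it: A7 must be made enantioenriched, and its axial chirality must cooperate with the face preference of A6. A silylallene unsubstituted at the silicon-bearing carbon tends to lose silicon without closing the ring. TiCl4 on a β-cyclopropyl enone risks homoconjugate opening of ring E. In A8 the functionality is badly placed: C2 has no oxygen, C3 carries silicon and C1–H must be removed.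
- Comparison: shorter to the carbon skeleton but longer in reagent synthesis and in corrections afterwards; the final union with the arene would be the same as in the chosen plan.

Key step: step 6

Assumptions:
- (+)-2-Carene is the (1S,6R) enantiomer; its two cyclopropane stereocentres become C6 and C7 of the target unchanged.
- 14 and 18 are carried as mixtures at C10 and C7' respectively, because both centres are ionised in step 12; their SMILES leave those centres undefined.
- Diethyl (2-methylallyl)phosphonate is used in place of a methallylphosphonium salt, whose semi-stabilised ylide would give an E/Z mixture that cannot be corrected safely next to a vinylcyclopropane.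

## Route

Step 1
Reactants: 1 (+)-2-carene
Product: 3 4-[cis-3-(dimethoxymethyl)-2,2-dimethylcyclopropyl]butan-2-one (keto acetal, cyclopropane carbons as in 1), via keto aldehyde 2 (not isolated)
Conditions: O3, CH2Cl2/MeOH, −78 °C; Me2S, −78 to 23 °C; then TsOH·H2O (cat.), 23 °C; NaHCO3
Reagents that add atoms: ozone, [O-][O+]=O; methanol, CO
Why: Ozonolysis with reductive work-up cleaves the trisubstituted alkene to a methyl ketone and a cyclopropanecarbaldehyde; in methanol with catalytic acid only the aldehyde is acetalised to a useful extent. No bond to C6 or C7 is touched, so the cis-cyclopropane is retained.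

Step 2
Reactants: 3 keto acetal
Product: 4 3-[cis-3-(dimethoxymethyl)-2,2-dimethylcyclopropyl]propanoic acid
Conditions: Br2, NaOH, H2O/dioxane, 0 °C; Na2SO3; NaH2PO4 to pH 4
Reagents that add atoms: sodium hydroxide, [Na+].[OH-]
Why: Haloform reaction: exhaustive bromination of the methyl group and hydroxide cleavage give the carboxylate. The acetal is inert to base and shields the aldehyde carbon from hypobromite; partial acetal loss on acidification is harmless because step 3 removes it anyway.

Step 3
Reactants: 4 acetal acid
Product: 6 3-(cis-3-formyl-2,2-dimethylcyclopropyl)-N-methoxy-N-methylpropanamide, via acetal amide 5 (not isolated)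
Conditions: 1,1'-carbonyldiimidazole, CH2Cl2, 23 °C; MeNHOMe·HCl; then 1 M HCl, THF, 23 °C
Reagents that add atoms: N,O-dimethylhydroxylamine hydrochloride, CNOC.Cl; water, O
Why: Amidation through the acyl imidazolide gives the Weinreb amide, and dilute aqueous acid then hydrolyses the dimethyl acetal without touching the amide. A cyclopropanecarbaldehyde enolises reluctantly, so the cis relationship should survive.

Step 4
Reactants: 6 aldehyde amide; 7 diethyl (2-methylallyl)phosphonate
Product: 8 N-methoxy-N-methyl-3-{cis-2,2-dimethyl-3-[(1E)-3-methylbuta-1,3-dienyl]cyclopropyl}propanamide
Conditions: 7, n-BuLi, THF, −78 °C; HMPA; 6, −78 to 23 °C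
Reagents that add atoms: none
Why: Horner–Wadsworth–Emmons olefination with a lithiated allylic phosphonate; HMPA favours attack through the α-carbon and elimination to the E alkene. At −78 °C the aldehyde reacts far faster than the Weinreb amide.

Step 5
Reactants: 8 dienyl amide
Product: 9 5-{cis-2,2-dimethyl-3-[(1E)-3-methylbuta-1,3-dienyl]cyclopropyl}pent-1-yn-3-one (dienyl ynone)
Conditions: HC≡CMgBr (0.5 M in THF), THF, 0 °C; inverse quench into cold 1 M HCl
Reagents that add atoms: ethynylmagnesium bromide, C#C[Mg]Br
Why: Weinreb ketone synthesis: the chelated tetrahedral adduct prevents over-addition. The acidic inverse quench protonates the released MeNHOMe so that it cannot add to the terminal ynone.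

Step 6
Reactants: 9 dienyl ynone
Product: 10 tricyclic dienone (cyclohexa-1,4-diene fused at C1–C5 to ring D, ring E cis-fused at C6–C7, C10 ketone, H5 anti to H6 and syn to C11)
Conditions: PhMe (0.01 M), BHT (5 mol %), degassed, 100 °C
Reagents that add atoms: none
Why: On heating, the s-cis diene and the ynone combine in a concerted, asynchronous (4+2) cycloaddition in which C2–C3 (most nucleophilic diene terminus to the ynone β-carbon) runs ahead of C1–C5; the closest known reaction type is the intramolecular Diels–Alder reaction of tethered diene–alkynones. The cyclohexa-1,4-diene (C1, C2, C3, C4, C7', C5) closes as the cycloadduct ring through both new σ bonds, and ring D (C1, C5, C6, C7, C8, C9, C10) closes as the tether ring through C1–C5, the cis-cyclopropane acting as a rigid spacer that turns the five-atom tether back over the diene. Regiochemistry is imposed by the tether and agrees with the electronic preference, and the alkyne leaves no stereocentre at C1 or C2, so no endo/exo question arises. The only new stereocentre, C5, is controlled by ring E: the dienyl group reacts in its bisected s-trans conformation, in which one face of C5 looks at C7 and the tether and the other at C11 and its endo methyl, so the alkyne can bond only on the face away from that methyl, which places H5 syn to C11 as in 20. The step needs the E diene (secured in step 4), access to the s-cis conformer (helped by the C4 methyl) and a temperature below that of the 1,5-homodienyl hydrogen shift of cis-alkyl vinylcyclopropanes; dilution and BHT suppress ynone oligomerisation. No Lewis acid is used, because a stepwise polar pathway would place positive charge on C5 next to the cyclopropane.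

Step 7
Reactants: 10 tricyclic dienone
Product: 11 epoxy enone (epoxide across C4–C7', oxygen anti to C6 and syn to H5)
Conditions: mCPBA, NaHCO3, CH2Cl2, 0 °C
Reagents that add atoms: mCPBA, OOC(=O)c1cccc(Cl)c1
Why: Prilezhaev epoxidation: the electron-rich trisubstituted C4=C7' alkene reacts in preference to the enone alkene. The peracid should approach the face of C7' opposite the C5–C6 bond, which ring D and ring E screen; this sets the C4 and C7' epoxide centres. The buffer protects the acid-labile epoxide and the skipped diene.

Step 8
Reactants: 11 epoxy enone
Product: 12 ring-contracted keto aldehyde (cyclopentene ring C; C4 bears methyl cis to C6 and CHO cis to H5)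
Conditions: MeAl(OAr)2 (Ar = 4-bromo-2,6-di-tert-butylphenyl; from Me3Al and 2 ArOH; 2.2 equiv), CH2Cl2, −78 °C
Reagents that add atoms: none
Why: Lewis-acid epoxide-to-aldehyde (Meinwald-type) rearrangement: the C4–O bond ionises at the tertiary carbon and C5 migrates from C7' to C4 anti to the departing oxygen. This inverts C4, retains C5 and so transfers the epoxide configuration to the quaternary centre. The bulky aluminium phenoxide favours carbon over hydride migration, and the low temperature disfavours proton loss from C3.

Step 9
Reactants: 12 keto aldehyde
Product: 13 keto acetal (C7' as dimethyl acetal)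
Conditions: HC(OMe)3, MeOH, PPTS (cat.), 23 °C
Reagents that add atoms: trimethyl orthoformate, COC(OC)OC; methanol, CO
Why: Acid-catalysed acetalisation is much faster for the aldehyde than for the conjugated ketone. The acetal masks C7' for the methyl addition and is the oxocarbenium precursor needed in step 12.

Step 10
Reactants: 13 keto acetal
Product: 14 tertiary allylic alcohol (C10 bears OH and methyl, both epimers)
Conditions: MeLi, CeCl3, THF, −78 °C; sat. aq. NH4Cl; Et3N-deactivated silica
Reagents that add atoms: methyllithium, [Li]C
Why: Organocerium 1,2-addition to the enone avoids enolisation at C3 or C9 and conjugate addition. The new C10 centre need not be controlled because it is ionised in step 12.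

Step 11
Reactants: 15 phloroglucinol
Product: 16 2,4-diformylphloroglucinol (2,4,6-trihydroxybenzene-1,3-dicarbaldehyde)
Conditions: POCl3, DMF (2.3 equiv each), EtOAc, 0 to 23 °C; then H2O
Reagents that add atoms: N,N-dimethylformamide, CN(C)C=O; water, O
Why: Vilsmeier–Haack formylation; the first two formyl groups deactivate the ring enough to hold the reaction at twofold substitution with controlled stoichiometry.

Step 12
Reactants: 14 tertiary allylic alcohol; 16 2,4-diformylphloroglucinol; 17 methallyltrimethylsilane
Product: 19 methallyl compound (complete ring system of 20 with CH2C(CH3)=CH2 on C7'), via benzylic methyl ether 18 (not isolated)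
Conditions: 16 (1.2 equiv), CSA (30 mol %), 3 Å MS, MeCN/CH2Cl2, 0 to 23 °C; then 17 (3 equiv), 0 °C
Reagents that add atoms: none
Why: Under the sulfonic acid the tertiary allylic alcohol ionises to the C10–C1–C2 allyl cation and the acetal to the C7' oxocarbenium; Friedel–Crafts attack of the single free carbon of 16 on C7' and capture of C2 by the neighbouring phenol oxygen (SN1'-type etherification, possible only cis to C7', which sets C2, while a trans ether can re-ionise) close ring B, and because the sieves remove water the released methanol caps C7' as 18. Only then is 17 added: Hosomi–Sakurai attack on the C7' cation (ortho-quinone methide) held in the bridged B/C bicycle should come from the face turned to the one-carbon bridge C3, away from the C1–C5 bridge that carries rings D and E, which gives the C7' configuration of 20 and keeps the silane from meeting the free allyl cation.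

Step 13
Reactants: 19 methallyl compound
Product: 20 CNP0388405.1
Conditions: H2 (1 atm), RhCl(PPh3)3 (10 mol %), PhH/EtOH, 23 °C
Reagents that add atoms: none
Why: Homogeneous hydrogenation with RhCl(PPh3)3 reduces an unhindered 1,1-disubstituted alkene far faster than the tetrasubstituted C1=C10 alkene. At room temperature it should not hydrogenolyse the allylic C2–O bond, open the cyclopropane or reduce the aryl aldehydes; no stereocentre is formed.

## Compound list

1 | (+)-2-carene, (1S,6R)-3,7,7-trimethylbicyclo[4.1.0]hept-2-ene | CC1=C[C@H]2[C@@H](CC1)C2(C)C | starting material
2 | cis-2,2-dimethyl-3-(3-oxobutyl)cyclopropane-1-carbaldehyde | CC(=O)CC[C@@H]1[C@H](C=O)C1(C)C | intermediate (not isolated)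
3 | 4-[cis-3-(dimethoxymethyl)-2,2-dimethylcyclopropyl]butan-2-one | CC(=O)CC[C@@H]1[C@H](C(OC)OC)C1(C)C | intermediate
4 | 3-[cis-3-(dimethoxymethyl)-2,2-dimethylcyclopropyl]propanoic acid | OC(=O)CC[C@@H]1[C@H](C(OC)OC)C1(C)C | intermediate
5 | 3-[cis-3-(dimethoxymethyl)-2,2-dimethylcyclopropyl]-N-methoxy-N-methylpropanamide | CON(C)C(=O)CC[C@@H]1[C@H](C(OC)OC)C1(C)C | intermediate (not isolated)
6 | 3-(cis-3-formyl-2,2-dimethylcyclopropyl)-N-methoxy-N-methylpropanamide | CON(C)C(=O)CC[C@@H]1[C@H](C=O)C1(C)C | intermediate
7 | diethyl (2-methylallyl)phosphonate | C=C(C)CP(=O)(OCC)OCC | starting material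
8 | N-methoxy-N-methyl-3-{cis-2,2-dimethyl-3-[(1E)-3-methylbuta-1,3-dienyl]cyclopropyl}propanamide | CON(C)C(=O)CC[C@@H]1[C@H](/C=C/C(C)=C)C1(C)C | intermediate
9 | 5-{cis-2,2-dimethyl-3-[(1E)-3-methylbuta-1,3-dienyl]cyclopropyl}pent-1-yn-3-one (dienyl ynone) | C#CC(=O)CC[C@@H]1[C@H](/C=C/C(C)=C)C1(C)C | intermediate
10 | tricyclic six–seven–three dienone (C10 ketone, C1=C2 and C4=C7' alkenes, H5 syn to C11) | O=C1C2=CCC(C)=C[C@H]2[C@H]3[C@@H](CC1)C3(C)C | intermediate
11 | C4–C7' epoxide of 10, oxygen anti to C6 | O=C1C2=CC[C@]3(C)O[C@@H]3[C@H]2[C@H]4[C@@H](CC1)C4(C)C | intermediate
12 | five–seven–three keto aldehyde (C10 ketone, C1=C2 alkene, C4 with methyl cis to C6 and CHO) | O=C1C2=CC[C@](C)(C=O)[C@H]2[C@H]3[C@@H](CC1)C3(C)C | intermediate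
13 | dimethyl acetal of 12 | O=C1C2=CC[C@](C)(C(OC)OC)[C@H]2[C@H]3[C@@H](CC1)C3(C)C | intermediate
14 | C10 tertiary allylic alcohol of 13 (C10 epimers) | CC1(O)C2=CC[C@](C)(C(OC)OC)[C@H]2[C@H]3[C@@H](CC1)C3(C)C | intermediate
15 | phloroglucinol | Oc1cc(O)cc(O)c1 | starting material
16 | 2,4-diformylphloroglucinol | O=Cc1c(O)cc(O)c(C=O)c1O | intermediate
17 | methallyltrimethylsilane | C=C(C)C[Si](C)(C)C | starting material
18 | ring-B closed benzylic methyl ether (OMe on C7', C7' epimers; otherwise as 20) | CC1=C2[C@H]([C@H]3[C@@H](CC1)C3(C)C)[C@]1(C)C[C@H]2Oc2c(C=O)c(O)c(C=O)c(O)c2C1OC | intermediate (not isolated)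
19 | methallyl compound (2-methylallyl on C7', otherwise as 20) | CC1=C2[C@H]([C@H]3[C@@H](CC1)C3(C)C)[C@]1(C)C[C@H]2Oc2c(C=O)c(O)c(C=O)c(O)c2[C@H]1CC(C)=C | intermediate
20 | CNP0388405.1 | CC1=C2[C@H]([C@H]3[C@@H](CC1)C3(C)C)[C@]1(C)C[C@H]2Oc2c(C=O)c(O)c(C=O)c(O)c2[C@H]1CC(C)C | target

## Step count and least certain steps

Total: 13 steps. Longest linear sequence: 12 steps (steps 1 to 10, 12 and 13, from 1 to 20); step 11 is a one-step branch.

Step 6 (key step). Closing the seven-membered ring may be slower than the homodienyl hydrogen shift that opens a cis-alkyl vinylcyclopropane on heating, or than oligomerisation of the terminal ynone, because the dienophile reaches C5 only after the five-atom tether is frozen. Fallback: from 9, conjugate addition of PhSO2Na (AcOH, EtOH) gives the (E)-β-(phenylsulfonyl)vinyl ketone F1. Its doubly activated alkene should undergo the same intramolecular cycloaddition at 25 to 60 °C to the sulfonyl ketone F2. DBU then eliminates benzenesulfinate across C1–C2 (the C1 proton is α to the ketone) and the route is rejoined at 10. The alkyne is replaced by an alkene dienophile with a traceless activating group, so the position of the new alkene is fixed by the leaving group.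

Step 8. After the C4–O bond opens, proton loss from C3 (which would give a conjugated dienone and then an arene) or hydride shift from C7' may outrun migration of C5; a free cation at C4 would also loosen the transfer of configuration. Fallback: from 10, NBS in aqueous acetone should give the bromohydrin F3 (bromonium anti to C6, water at C4). K2CO3 in MeOH closes it to the epoxide F4 with oxygen syn to C6. LiBr/HMPA in benzene at 80 °C then opens F4 at C4 to a trans bromohydrin salt, in whose diequatorial conformer only the C7'–C5 ring bond is antiperiplanar to C4–Br; C5 migrates with loss of bromide. Two inversions at C4 lead to the same aldehyde, and the route is rejoined at 12.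

Step 12. Three things may go wrong: carbon–carbon bond formation by the allyl cation (at the free carbon of 16 or, later, with 17) before the ether ring is closed; slow arylation of the hindered C7' oxocarbenium; and attack on the C7' cation before ring B exists or from the face of the C1–C5 bridge, which would erode control of C7'. Fallback: from 12 and 15, CSA-mediated condensation at C7' with oxa-Michael closure of ring B onto the enone (no allyl cation exists at this stage), followed by 17, should give the ketone F5. H2 over Pd/C gives the isobutyl ketone F6, MeLi/CeCl3 the tertiary alcohol F7, and CSA dehydration the tetrasubstituted alkene F8. Vilsmeier diformylation (POCl3, DMF) at the two free ring carbons then rejoins the route at 20, bypassing step 13.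

Step 4. The lithiated allylic phosphonate may react partly through its γ-carbon or give incomplete E selectivity, and the basic medium may epimerise the cis-aldehyde. Fallback: from 6, Wittig reaction with the stabilised ylide Ph3P=CHC(O)CH3 (CH2Cl2, 23 °C) gives the (E)-enone F9; methylenation of its ketone with Ph3P=CH2 (THF, 0 °C) rejoins the route at 8.

## Further compounds

F1 | step 6 | (E)-β-(phenylsulfonyl)vinyl ketone from 9 | O=C(/C=C/S(=O)(=O)c1ccccc1)CC[C@@H]1[C@H](/C=C/C(C)=C)C1(C)C
F2 | step 6 | sulfonyl ketone cycloadduct (C1–H, C2–SO2Ph, mixture at C1 and C2) | O=C1C2C(S(=O)(=O)c3ccccc3)CC(C)=C[C@H]2[C@H]4[C@@H](CC1)C4(C)C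
F3 | step 8 | bromohydrin of 10 (OH on C4 syn to C6, Br on C7' anti to C6) | O=C1C2=CC[C@@](C)(O)[C@H](Br)[C@H]2[C@H]3[C@@H](CC1)C3(C)C
F4 | step 8 | C4–C7' epoxide of 10, oxygen syn to C6 | O=C1C2=CC[C@@]3(C)O[C@H]3[C@H]2[C@H]4[C@@H](CC1)C4(C)C
F5 | step 12 | ring-B closed C10 ketone without formyl groups, methallyl on C7' (C1 epimers) | O=C1C2[C@H]([C@H]3[C@@H](CC1)C3(C)C)[C@]1(C)C[C@H]2Oc2cc(O)cc(O)c2[C@H]1CC(C)=C
F6 | step 12 | isobutyl ketone from F5 | O=C1C2[C@H]([C@H]3[C@@H](CC1)C3(C)C)[C@]1(C)C[C@H]2Oc2cc(O)cc(O)c2[C@H]1CC(C)C
F7 | step 12 | C10 tertiary alcohol from F6 (C1 and C10 epimers) | CC1(O)C2[C@H]([C@H]3[C@@H](CC1)C3(C)C)[C@]1(C)C[C@H]2Oc2cc(O)cc(O)c2[C@H]1CC(C)C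
F8 | step 12 | bis-desformyl analogue of 20 | CC1=C2[C@H]([C@H]3[C@@H](CC1)C3(C)C)[C@]1(C)C[C@H]2Oc2cc(O)cc(O)c2[C@H]1CC(C)C
F9 | step 4 | (E)-enone Weinreb amide from 6 | CON(C)C(=O)CC[C@@H]1[C@H](/C=C/C(C)=O)C1(C)C
A1 | alternative 1 | acyclic vinyl diazoketone with (E)-diene | C=C(C)C(=[N+]=[N-])C(=O)C[C@@](C)(/C=C/C=C)[C@H](CC(C)C)c1c(O[Si](C)(C)C(C)(C)C)cc(OCOC)cc1OCOC
A2 | alternative 1 | hydroazulenone with C2 ketone, C1=C10 and C6=C7 alkenes | CC1=C2[C@H](C=CCC1)[C@](C)(CC2=O)[C@H](CC(C)C)c1c(O[Si](C)(C)C(C)(C)C)cc(OCOC)cc1OCOC
A3 | alternative 2 | C2 ethynyl ether of the tricyclic terpenoid acetal | CC1=C2[C@H]([C@H]3[C@@H](CC1)C3(C)C)[C@@](C)(C(OC)OC)C[C@H]2OC#C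
A4 | alternative 2 | 3-(benzyloxy)cyclobut-2-en-1-one | O=C1C=C(OCc2ccccc2)C1
A5 | alternative 2 | terpene 3-benzyloxy-5-hydroxyphenyl ether | CC1=C2[C@H]([C@H]3[C@@H](CC1)C3(C)C)[C@@](C)(C(OC)OC)C[C@H]2Oc1cc(O)cc(OCc2ccccc2)c1
A6 | alternative 3 | carene-derived 8,8-dimethylbicyclo[5.1.0]oct-2-en-4-one | O=C1C=C[C@H]2[C@@H](CC1)C2(C)C
A7 | alternative 3 | (aR)-4-(tert-butyldimethylsilyloxy)-3-methyl-1-(trimethylsilyl)buta-1,2-diene | C[Si](C)(C)C([H])=[C@]=C(C)CO[Si](C)(C)C(C)(C)C
A8 | alternative 3 | cis-fused hydroazulenone with C3 vinylsilane | O=C1[C@H]2C=C([Si](C)(C)C)[C@](C)(CO[Si](C)(C)C(C)(C)C)[C@H]2[C@H]3[C@@H](CC1)C3(C)C
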